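## Analysis of the target

CNP0187343.0 (29, C36H26O19) is an achiral, unbranched hexamer of phloroglucinol. Six benzene rings A–F are joined by five diaryl ether oxygens, O1 (A–B) to O5 (E–F); there are fourteen free phenolic hydroxyls and no stereocentre. Ring A is a 2,4,6-trihydroxyphenyl group and ring F a 3,4,5-trihydroxyphenyl group. Rings B–E are 3,5-dihydroxy-1,4-phenylenedioxy units in which C1 carries the oxygen from the preceding ring and C4 the oxygen to the next ring. Every ether oxygen therefore links a carbon flanked by two oxygenated carbons to a carbon flanked by two C–H, so each ether is di-ortho-substituted on one side and both partners are electron-rich. The only sensitive function is the polyphenol itself, which oxidises easily in air, above all under base, and must stay masked until the last step. The difficulty lies in making hindered, electron-rich diaryl ethers repeatedly and in handling near-identical oligomers. The strategy rests on ring C: C1 bears O2 between C2–H and C6–H, C3 and C5 bear hydroxyls, and C4 bears O3 between them. This is the resorcinol pattern that an oxygenated vinylketene and an aryloxyalkyne deliver, so ring C can be made from open-chain carbons that already carry O2 and O3.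

## Retrosynthetic reasoning

**29 ⇒ 28.** Thirteen O–alkyl bonds are cut (twelve methyl ethers, one ethyl ether). Methyl ethers survive copper couplings, organolithium, peracid and heat, and one Lewis-acid dealkylation removes them all without touching the diaryl ethers. The forward step only has to be exhaustive.

**28 ⇒ 9 + 23.** Ring C is cut at C2–C3 and C1–C6. Ring C is the central ring, so the cut splits the hexamer into a two-ring and a three-ring piece. Its two ether oxygens, O2 and O3, come in ready-made: O2 as the oxygen of ynol ether 9, O3 as the 4-aryloxy group of cyclobutenone 23. The forward reaction is a thermal cascade that inserts the two alkyne carbons of 9 between C1 and C2 of 23 and ends in a phenol. Neither of the two most central ethers has to be made by a coupling between two large fragments.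

**23 ⇒ 19 + 20.** The four-membered ring is cut into aryloxyketene 22 and alkyne 20. The ketene comes from acid 19 through chloride 21. The forward (2+2) addition must place the ethoxy group at C3 and the aryloxy group at C4; the polarity of both partners ensures this.

**19 ⇒ 18 ⇒ 16 + 17.** The O–CH2 bond is cut. Phenol 16 has its hydroxyl on the unhindered C1 of ring D, so a plain Williamson alkylation with 17 followed by ester hydrolysis suffices.

**16 ⇒ 14.** The C1–O bond of ring D is traced back to a formyl group. This hydroxyl must be the only free one in the three-ring piece and must sit on the carbon between two C–H. An aldehyde para to the hindered hydroxyl of 10 marks exactly that carbon, survives two copper couplings, and is converted by a peracid through formate 15.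

**14 ⇒ 12 + 13, and 12 ⇒ 11 ⇒ 10 + 2.** O5 and O4 are cut so that the oxygen always belongs to the di-ortho-methoxy phenol and the carbon to an aryl bromide with free ortho positions. This is the only polarity that keeps the hindrance off the halide. Bromide 13 supplies ring F. Bromide 2 supplies ring E with its own hindered hydroxyl masked as a benzyl ether, freed by hydrogenolysis before the next coupling.

**9 ⇒ 7 ⇒ 5 + 6.** The alkyne is traced to dichlorovinyl ether 7, made from phenol 5 and 6. Two equivalents of an alkyllithium turn 7 into acetylide 8, which is protonated. The ynol ether is introduced last in this arm because it is the least robust group.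

**5 ⇒ 4 ⇒ 3 + 2, and 2 ⇒ 1.** O1 is cut with the same polarity: hindered phenol 3 as nucleophile, bromide 2 as electrophile, then debenzylation. Block 2 is made once by benzylation of 1 and serves both arms.

## Alternatives that were turned down

**Alternative 1:** Here the C3–O and C5–O bonds of rings A to E are disconnected, ten hydroxyl oxygens traced back to ten formyl groups. The forward key step treats deca-aldehyde A2 with a peracid so that all ten aryl groups migrate, giving decaformate A1. In its favour, two formyl groups flanking C4 of each ring make every hindered ether an activated fluoride displacement. That is more dependable than the copper couplings of steps 2, 6 and 8, and on this point the alternative is stronger. Against it, ten Baeyer–Villiger events must all go by aryl migration on rings that each carry a second acceptor and only a weakly donating, shared ether oxygen. Hydride migration to the carboxylic acid competes at every site, and any small share is multiplied over ten sites into an inseparable mixture. Each site also needs a redox step that the chosen route needs only once (step 9, on an electron-rich ring). The chosen strategy gives up the easy ether formation. In return all oxygens come in with purchased building blocks, and the only multi-site event is a dealkylation.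

**Alternative 2:** Ring E is disconnected at C2–C3 and C5–C6 into the four-ring glutaconate A4 and malonate A5. Forward, the dienolate of A4 is acylated at both ends by A5 and the ring closes to diester A3. In its favour, it also makes a ring from open-chain carbons with O4 and O5 in place. It uses cheap enolate chemistry without a sensitive ynol ether or cyclobutenone, and the ring is symmetric, so there is no regiochemical question; on these points it is at least as good. Against it, A5 has an acidic C–H between two esters. The dienolate of A4 will deprotonate it rather than attack its hindered ester carbonyls, and the enolate of A5 no longer acylates. The two ester groups of A3 must afterwards be hydrolysed and decarboxylated. The ring made is the fifth of six, so A4 needs three hindered ether couplings in a row before the key step. The chosen strategy cuts in the middle (two rings plus three), carries no carbon that must be removed later, and runs its cascade without base.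

**Alternative 3:** Ring F is disconnected at C3–C4 and traced to pyranone A7, which carries rings A to E on its C4 oxygen. Forward, methoxide opens the lactone and the carbanion next to the methoxy group attacks the freed ester, closing ring F as the 2-methoxyresorcinol A6. In its favour, the step is mild and biomimetic, its regiochemistry is fixed by connectivity, and O5 is set by adding a phenol to a pyranone, easier than a copper coupling; on that point it is stronger. Against it, ring F is the one ring that can simply be bought as bromide 13, so the ring construction is spent where it gains nothing. All four other ethers must be built linearly first. Methoxide can also add to C4 or C6 of A7 and expel the five-ring phenoxide, a good leaving group, which would destroy the most advanced intermediate. The chosen strategy uses its ring construction on ring C, where it removes two hindered ethers from the coupling problem and halves the longest chain of couplings.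

Key step: step 13

Remark on the chemistry: compounds 1, 3, 6, 10, 13, 17 and 20 (20 as a solution in hexanes) are taken as purchased; 23 is racemic, which does not matter because its stereocentre is lost when ring C becomes aromatic.

## Route

Step 1
Reactants: 1 4-bromo-2,6-dimethoxyphenol
Product: 2 2-(benzyloxy)-5-bromo-1,3-dimethoxybenzene
Conditions: BnBr, K2CO3, DMF, rt → 50 °C
Reagents that add atoms: benzyl bromide, BrCc1ccccc1
Why: Williamson O-benzylation of the phenoxide; the benzyl ether masks the hindered hydroxyl so that 2 serves in both arms as an aryl bromide with free ortho positions.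

Step 2
Reactants: 3 2,4,6-trimethoxyphenol; 2 2-(benzyloxy)-5-bromo-1,3-dimethoxybenzene
Product: 4 2-[4-(benzyloxy)-3,5-dimethoxyphenoxy]-1,3,5-trimethoxybenzene
Conditions: CuI (10 mol %), picolinic acid (20 mol %), K3PO4, DMSO, 90 °C, argon
Reagents that add atoms: none
Why: Ligand-accelerated Ullmann diaryl ether coupling forming O1; the hindrance sits on the phenoxide and the bromide has free ortho positions, the combination these conditions are known to handle.

Step 3
Reactants: 4 2-[4-(benzyloxy)-3,5-dimethoxyphenoxy]-1,3,5-trimethoxybenzene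
Product: 5 2,6-dimethoxy-4-(2,4,6-trimethoxyphenoxy)phenol
Conditions: H2 (1 atm), Pd/C (palladium on carbon), EtOAc, rt
Reagents that add atoms: none
Why: Hydrogenolysis of the benzyl ether; methyl and diaryl ethers are inert to it.

Step 4
Reactants: 5 2,6-dimethoxy-4-(2,4,6-trimethoxyphenoxy)phenol; 6 trichloroethene
Product: 7 2-{[(E)-1,2-dichloroethenyl]oxy}-1,3-dimethoxy-5-(2,4,6-trimethoxyphenoxy)benzene
Conditions: K2CO3, DMF, 70 °C
Reagents that add atoms: none
Why: Base turns trichloroethene into dichloroethyne in the flask and anti addition of the phenoxide gives the (E)-dichlorovinyl ether, the known preparation of aryl 1,2-dichlorovinyl ethers.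

Step 5
Reactants: 7 2-{[(E)-1,2-dichloroethenyl]oxy}-1,3-dimethoxy-5-(2,4,6-trimethoxyphenoxy)benzene
Product: 9 2-(ethynyloxy)-1,3-dimethoxy-5-(2,4,6-trimethoxyphenoxy)benzene, via lithium aryloxyethynide 8 (not isolated)
Conditions: n-BuLi (2.2 equiv), THF, −78 → −40 °C; then H2O, −78 → 0 °C
Reagents that add atoms: none
Why: Deprotonation and loss of LiCl give the chloroalkynyl ether, a second equivalent of n-BuLi exchanges chlorine for lithium to give 8, and protonation gives the terminal aryl ynol ether (the established dichlorovinyl ether route to ynol ethers); the low temperature keeps n-BuLi from metalating the ring positions between two oxygens.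

Step 6
Reactants: 10 4-hydroxy-3,5-dimethoxybenzaldehyde (syringaldehyde); 2 2-(benzyloxy)-5-bromo-1,3-dimethoxybenzene
Product: 11 4-[4-(benzyloxy)-3,5-dimethoxyphenoxy]-3,5-dimethoxybenzaldehyde
Conditions: CuCl (0.5 equiv), 2,2,6,6-tetramethylheptane-3,5-dione (0.25 equiv), Cs2CO3, NMP, 120 °C, argon
Reagents that add atoms: none
Why: Ullmann diaryl ether coupling forming O4, run with the diketone-accelerated copper system because the phenoxide of 10 is hindered and weakened by the para formyl group; the aldehyde cannot enolise and should survive the carbonate base.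

Step 7
Reactants: 11 4-[4-(benzyloxy)-3,5-dimethoxyphenoxy]-3,5-dimethoxybenzaldehyde
Product: 12 4-(4-hydroxy-3,5-dimethoxyphenoxy)-3,5-dimethoxybenzaldehyde
Conditions: H2 (1 atm), Pd/C (palladium on carbon), EtOAc, rt, stopped when 11 is consumed
Reagents that add atoms: none
Why: Benzyl ether hydrogenolysis; an electron-rich aryl aldehyde is reduced much more slowly than the benzyl ether is cleaved in a neutral aprotic solvent at atmospheric pressure.

Step 8
Reactants: 12 4-(4-hydroxy-3,5-dimethoxyphenoxy)-3,5-dimethoxybenzaldehyde; 13 5-bromo-1,2,3-trimethoxybenzene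
Product: 14 4-[3,5-dimethoxy-4-(3,4,5-trimethoxyphenoxy)phenoxy]-3,5-dimethoxybenzaldehyde
Conditions: CuI (10 mol %), picolinic acid (20 mol %), K3PO4, DMSO, 100 °C, argon
Reagents that add atoms: none
Why: Second ligand-accelerated Ullmann coupling, forming O5 with the same polarity as step 2; the phenoxide of 12 is electron-rich (para aryloxy) and the aldehyde is a spectator.

Step 9
Reactants: 14 4-[3,5-dimethoxy-4-(3,4,5-trimethoxyphenoxy)phenoxy]-3,5-dimethoxybenzaldehyde
Product: 16 3,5-dimethoxy-4-[3,5-dimethoxy-4-(3,4,5-trimethoxyphenoxy)phenoxy]phenol, via aryl formate 15 (not isolated)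
Conditions: mCPBA, CH2Cl2, 0 °C → rt; then Et3N (cat.), MeOH, rt
Reagents that add atoms: mCPBA (3-chloroperoxybenzoic acid), OOC(=O)c1cccc(Cl)c1
Why: Baeyer–Villiger oxidation of an aryl aldehyde whose ring has a para aryloxy donor, so the aryl group migrates (as with 3,4,5-trimethoxybenzaldehyde); the labile aryl formate is cleaved by methanol to the single free phenol of the three-ring arm.

Step 10
Reactants: 16 3,5-dimethoxy-4-[3,5-dimethoxy-4-(3,4,5-trimethoxyphenoxy)phenoxy]phenol; 17 ethyl bromoacetate
Product: 18 ethyl 2-{3,5-dimethoxy-4-[3,5-dimethoxy-4-(3,4,5-trimethoxyphenoxy)phenoxy]phenoxy}acetate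
Conditions: K2CO3, acetone, reflux
Reagents that add atoms: none
Why: Williamson alkylation of an unhindered phenoxide with an activated primary bromide.

Step 11
Reactants: 18 ethyl 2-{3,5-dimethoxy-4-[3,5-dimethoxy-4-(3,4,5-trimethoxyphenoxy)phenoxy]phenoxy}acetate
Product: 19 2-{3,5-dimethoxy-4-[3,5-dimethoxy-4-(3,4,5-trimethoxyphenoxy)phenoxy]phenoxy}acetic acid
Conditions: LiOH·H2O, THF/H2O, rt; then 1 M HCl
Reagents that add atoms: lithium hydroxide, [Li+].[OH-]
Why: Ester saponification; nothing else in 18 reacts with hydroxide.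

Step 12
Reactants: 19 2-{3,5-dimethoxy-4-[3,5-dimethoxy-4-(3,4,5-trimethoxyphenoxy)phenoxy]phenoxy}acetic acid; 20 ethoxyethyne
Product: 23 rac-4-{3,5-dimethoxy-4-[3,5-dimethoxy-4-(3,4,5-trimethoxyphenoxy)phenoxy]phenoxy}-3-ethoxycyclobut-2-en-1-one, via aryloxyacetyl chloride 21 (not isolated), via aryloxyketene 22 (not isolated)
Conditions: (COCl)2, DMF (cat.), CH2Cl2, 0 °C → rt, concentrate; then 20 (3 equiv), Et3N, CH2Cl2, 0 °C → rt, slow addition of 21; filtration through Et3N-deactivated silica
Reagents that add atoms: none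
Why: Dehydrochlorination of 21 gives aryloxyketene 22, which adds (2+2) to the ynol ether as ketenes generally do: the ketene carbonyl carbon bonds to the alkyne CH and the aryloxy carbon to the ethoxy carbon, giving the 3-ethoxy-4-aryloxy isomer. Excess 20 and slow addition hold down ketene dimerisation; the new stereocentre is formed racemic and is lost in step 13.

Step 13
Reactants: 9 2-(ethynyloxy)-1,3-dimethoxy-5-(2,4,6-trimethoxyphenoxy)benzene; 23 rac-4-{3,5-dimethoxy-4-[3,5-dimethoxy-4-(3,4,5-trimethoxyphenoxy)phenoxy]phenoxy}-3-ethoxycyclobut-2-en-1-one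
Product: 28 5-[2,6-dimethoxy-4-(2,4,6-trimethoxyphenoxy)phenoxy]-2-{3,5-dimethoxy-4-[3,5-dimethoxy-4-(3,4,5-trimethoxyphenoxy)phenoxy]phenoxy}-3-ethoxyphenol, via vinylketene 24 (not isolated), via 4-vinylcyclobutenone 25 (not isolated), via dienylketene 26 (not isolated), via cyclohexadienone 27 (not isolated)
Conditions: 9 (1.3 equiv), toluene (0.5 M), 80 °C then 110 °C, argon, sealed tube
Reagents that add atoms: none
Why: Heating opens 23 by a four-electron conrotatory electrocyclic ring opening, the C4 aryloxy donor turning outward, to vinylketene 24. The terminal CH carbon of ynol ether 9 attacks the ketene carbonyl carbon of 24 and (2+2) adduct 25 forms, which places the ynol oxygen 1,3 to the future hydroxyl. 25 reopens to dienylketene 26, which closes ring C by a thermally allowed disrotatory six-electron electrocyclisation between the ketene carbon and the aryloxy-bearing terminus, and dienone 27 tautomerises to phenol 28; in sum the two alkyne carbons are inserted between C1 and C2 of 23, so C2–C3 and C1–C6 of ring C are the new bonds. This is the Danheiser benzannulation of a cyclobutenone with a heteroatom-substituted alkyne; the closest cases are alkoxy- and silyloxyalkynes, and an aryloxyalkyne with a 4-aryloxy-3-alkoxycyclobutenone is a new pairing within that class. No stereocentre remains, since those of 23, 25 and 27 are erased on aromatisation. The one regiochemistry required follows from the polarisation of both partners (electrophilic ketene carbon, nucleophilic β-carbon of the ynol ether). The cascade must outrun ketene dimerisation, which high concentration and excess 9 favour, and 9 has no alkyl C–H on its oxygen substituent, so it cannot fragment by a retro-ene path. Both crowded ethers of ring C, O2 and O3, are carried in as the alkyne substituent and the ketene substituent.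

Step 14
Reactants: 28 5-[2,6-dimethoxy-4-(2,4,6-trimethoxyphenoxy)phenoxy]-2-{3,5-dimethoxy-4-[3,5-dimethoxy-4-(3,4,5-trimethoxyphenoxy)phenoxy]phenoxy}-3-ethoxyphenol
Product: 29 CNP0187343.0, 2-{3,5-dihydroxy-4-[3,5-dihydroxy-4-(3,5-dihydroxy-4-{3,5-dihydroxy-4-[(3,4,5-trihydroxyphenyl)oxy]phenoxy}phenoxy)phenoxy]phenoxy}benzene-1,3,5-triol
Conditions: BBr3 (excess, more than 2 equiv per ether), CH2Cl2, −78 °C → rt, argon; then H2O, 0 °C; degassed solvents in work-up
Reagents that add atoms: none
Why: Lewis-acid dealkylation of aryl alkyl ethers; BBr3 cleaves the twelve methyl ethers and the ethyl ether at the alkyl–oxygen bond and leaves the five diaryl ethers intact, since neither side of a diaryl ether can undergo bromide attack at carbon.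

## Compound list

1 | 4-bromo-2,6-dimethoxyphenol | COc1cc(Br)cc(OC)c1O | starting material
2 | 2-(benzyloxy)-5-bromo-1,3-dimethoxybenzene | COc1cc(Br)cc(OC)c1OCc1ccccc1 | intermediate
3 | 2,4,6-trimethoxyphenol | COc1cc(OC)c(O)c(OC)c1 | starting material
4 | 2-[4-(benzyloxy)-3,5-dimethoxyphenoxy]-1,3,5-trimethoxybenzene | COc1cc(OC)c(Oc2cc(OC)c(OCc3ccccc3)c(OC)c2)c(OC)c1 | intermediate
5 | 2,6-dimethoxy-4-(2,4,6-trimethoxyphenoxy)phenol | COc1cc(OC)c(Oc2cc(OC)c(O)c(OC)c2)c(OC)c1 | intermediate
6 | trichloroethene | ClC=C(Cl)Cl | starting material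
7 | 2-{[(E)-1,2-dichloroethenyl]oxy}-1,3-dimethoxy-5-(2,4,6-trimethoxyphenoxy)benzene | COc1cc(OC)c(Oc2cc(OC)c(O/C(Cl)=C\Cl)c(OC)c2)c(OC)c1 | intermediate
8 | lithium 2-[2,6-dimethoxy-4-(2,4,6-trimethoxyphenoxy)phenoxy]ethynide | [Li]C#COc1c(OC)cc(Oc2c(OC)cc(OC)cc2OC)cc1OC | intermediate
9 | 2-(ethynyloxy)-1,3-dimethoxy-5-(2,4,6-trimethoxyphenoxy)benzene | C#COc1c(OC)cc(Oc2c(OC)cc(OC)cc2OC)cc1OC | intermediate
10 | 4-hydroxy-3,5-dimethoxybenzaldehyde (syringaldehyde) | COc1cc(C=O)cc(OC)c1O | starting material
11 | 4-[4-(benzyloxy)-3,5-dimethoxyphenoxy]-3,5-dimethoxybenzaldehyde | COc1cc(C=O)cc(OC)c1Oc1cc(OC)c(OCc2ccccc2)c(OC)c1 | intermediate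
12 | 4-(4-hydroxy-3,5-dimethoxyphenoxy)-3,5-dimethoxybenzaldehyde | COc1cc(C=O)cc(OC)c1Oc1cc(OC)c(O)c(OC)c1 | intermediate
13 | 5-bromo-1,2,3-trimethoxybenzene | COc1cc(Br)cc(OC)c1OC | starting material
14 | 4-[3,5-dimethoxy-4-(3,4,5-trimethoxyphenoxy)phenoxy]-3,5-dimethoxybenzaldehyde | COc1cc(C=O)cc(OC)c1Oc1cc(OC)c(Oc2cc(OC)c(OC)c(OC)c2)c(OC)c1 | intermediate
15 | 3,5-dimethoxy-4-[3,5-dimethoxy-4-(3,4,5-trimethoxyphenoxy)phenoxy]phenyl formate | O=COc1cc(OC)c(Oc2cc(OC)c(Oc3cc(OC)c(OC)c(OC)c3)c(OC)c2)c(OC)c1 | intermediate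
16 | 3,5-dimethoxy-4-[3,5-dimethoxy-4-(3,4,5-trimethoxyphenoxy)phenoxy]phenol | Oc1cc(OC)c(Oc2cc(OC)c(Oc3cc(OC)c(OC)c(OC)c3)c(OC)c2)c(OC)c1 | intermediate
17 | ethyl bromoacetate | CCOC(=O)CBr | starting material
18 | ethyl 2-{3,5-dimethoxy-4-[3,5-dimethoxy-4-(3,4,5-trimethoxyphenoxy)phenoxy]phenoxy}acetate | CCOC(=O)COc1cc(OC)c(Oc2cc(OC)c(Oc3cc(OC)c(OC)c(OC)c3)c(OC)c2)c(OC)c1 | intermediate
19 | 2-{3,5-dimethoxy-4-[3,5-dimethoxy-4-(3,4,5-trimethoxyphenoxy)phenoxy]phenoxy}acetic acid | OC(=O)COc1cc(OC)c(Oc2cc(OC)c(Oc3cc(OC)c(OC)c(OC)c3)c(OC)c2)c(OC)c1 | intermediate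
20 | ethoxyethyne | CCOC#C | starting material
21 | 2-{3,5-dimethoxy-4-[3,5-dimethoxy-4-(3,4,5-trimethoxyphenoxy)phenoxy]phenoxy}acetyl chloride | ClC(=O)COc1cc(OC)c(Oc2cc(OC)c(Oc3cc(OC)c(OC)c(OC)c3)c(OC)c2)c(OC)c1 | intermediate
22 | 2-{3,5-dimethoxy-4-[3,5-dimethoxy-4-(3,4,5-trimethoxyphenoxy)phenoxy]phenoxy}ethen-1-one (aryloxyketene) | O=C=COc1cc(OC)c(Oc2cc(OC)c(Oc3cc(OC)c(OC)c(OC)c3)c(OC)c2)c(OC)c1 | intermediate
23 | rac-4-{3,5-dimethoxy-4-[3,5-dimethoxy-4-(3,4,5-trimethoxyphenoxy)phenoxy]phenoxy}-3-ethoxycyclobut-2-en-1-one | CCOC1=CC(=O)C1Oc1cc(OC)c(Oc2cc(OC)c(Oc3cc(OC)c(OC)c(OC)c3)c(OC)c2)c(OC)c1 | intermediate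
24 | (3Z)-4-{3,5-dimethoxy-4-[3,5-dimethoxy-4-(3,4,5-trimethoxyphenoxy)phenoxy]phenoxy}-3-ethoxybuta-1,3-dien-1-one (vinylketene; aryloxy trans to the ketenyl carbon) | O=C=C/C(OCC)=C/Oc1cc(OC)c(Oc2cc(OC)c(Oc3cc(OC)c(OC)c(OC)c3)c(OC)c2)c(OC)c1 | intermediate
25 | rac-3-[2,6-dimethoxy-4-(2,4,6-trimethoxyphenoxy)phenoxy]-4-[(Z)-2-{3,5-dimethoxy-4-[3,5-dimethoxy-4-(3,4,5-trimethoxyphenoxy)phenoxy]phenoxy}-1-ethoxyethenyl]cyclobut-2-en-1-one | O=C1C=C(Oc2c(OC)cc(Oc3c(OC)cc(OC)cc3OC)cc2OC)C1/C(OCC)=C/Oc1cc(OC)c(Oc2cc(OC)c(Oc3cc(OC)c(OC)c(OC)c3)c(OC)c2)c(OC)c1 | intermediate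
26 | (3E,5Z)-3-[2,6-dimethoxy-4-(2,4,6-trimethoxyphenoxy)phenoxy]-6-{3,5-dimethoxy-4-[3,5-dimethoxy-4-(3,4,5-trimethoxyphenoxy)phenoxy]phenoxy}-5-ethoxyhexa-1,3,5-trien-1-one (dienylketene; ketenyl carbon and C5 cis across C3=C4) | O=C=C/C(Oc1c(OC)cc(Oc2c(OC)cc(OC)cc2OC)cc1OC)=C\C(OCC)=C\Oc1cc(OC)c(Oc2cc(OC)c(Oc3cc(OC)c(OC)c(OC)c3)c(OC)c2)c(OC)c1 | intermediate
27 | rac-3-[2,6-dimethoxy-4-(2,4,6-trimethoxyphenoxy)phenoxy]-6-{3,5-dimethoxy-4-[3,5-dimethoxy-4-(3,4,5-trimethoxyphenoxy)phenoxy]phenoxy}-5-ethoxycyclohexa-2,4-dien-1-one | O=C1C=C(Oc2c(OC)cc(Oc3c(OC)cc(OC)cc3OC)cc2OC)C=C(OCC)C1Oc1cc(OC)c(Oc2cc(OC)c(Oc3cc(OC)c(OC)c(OC)c3)c(OC)c2)c(OC)c1 | intermediate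
28 | 5-[2,6-dimethoxy-4-(2,4,6-trimethoxyphenoxy)phenoxy]-2-{3,5-dimethoxy-4-[3,5-dimethoxy-4-(3,4,5-trimethoxyphenoxy)phenoxy]phenoxy}-3-ethoxyphenol | COc1cc(OC)c(Oc2cc(OC)c(Oc3cc(O)c(Oc4cc(OC)c(Oc5cc(OC)c(Oc6cc(OC)c(OC)c(OC)c6)c(OC)c5)c(OC)c4)c(OCC)c3)c(OC)c2)c(OC)c1 | intermediate
29 | CNP0187343.0, 2-{3,5-dihydroxy-4-[3,5-dihydroxy-4-(3,5-dihydroxy-4-{3,5-dihydroxy-4-[(3,4,5-trihydroxyphenyl)oxy]phenoxy}phenoxy)phenoxy]phenoxy}benzene-1,3,5-triol | Oc1cc(O)c(Oc2cc(O)c(Oc3cc(O)c(Oc4cc(O)c(Oc5cc(O)c(Oc6cc(O)c(O)c(O)c6)c(O)c5)c(O)c4)c(O)c3)c(O)c2)c(O)c1 | target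

## Step count and risks

Total: 14 steps. Longest linear sequence: 10 steps (1, 6, 7, 8, 9, 10, 11, 12, 13, 14); the two-ring arm (steps 1–5) joins at step 13.

**Step 13 (key step).** Vinylketene 24 carries two oxygen donors and is a weak electrophile, and aryl ynol ether 9 is a weaker nucleophile than an alkyl ynol ether. The bimolecular (2+2) addition may therefore lose to reclosure and dimerisation of the ketene or to thermal oligomerisation of the alkyne. The phenol formed can also be acylated by ketene intermediates; a mild methanolysis of the crude product would return such esters to 28. Fallback: a convergent ether coupling that gives up the ring construction, setting out from 5, 2 and 16 and returning at 29.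
- 5 and 2 are coupled under the conditions of step 2 to 2-{4-[4-(benzyloxy)-3,5-dimethoxyphenoxy]-3,5-dimethoxyphenoxy}-1,3,5-trimethoxybenzene F1.
- Hydrogenolysis as in step 3 frees the three-ring phenol 4-[2,6-dimethoxy-4-(2,4,6-trimethoxyphenoxy)phenoxy]-2,6-dimethoxyphenol F2.
- 16 is converted with Tf2O and pyridine into its aryl triflate F3.
- Palladium-catalysed diaryl ether formation between F2 and F3 (Pd(OAc)2, a bulky di-tert-butylbiarylphosphine, K3PO4, toluene, 100 °C) gives the permethylated hexamer F4.
- BBr3 as in step 14 converts F4 into 29.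

**Step 12.** The aryloxyketene may dimerise faster than it is trapped. The acid chloride may acylate the strongly activated ring D intramolecularly. The vinylogous ester of 23 may hydrolyse on silica. Fallback: generate the same vinylketene without a cyclobutenone, setting out from 16 and returning at 28 (through 24 in the flask).
- 16 is alkylated (K2CO3, DMF) with purchased ethyl (2E)-4-chloro-3-ethoxybut-2-enoate to the ethyl (2E)-4-aryloxy-3-ethoxybut-2-enoate F5.
- LiOH gives the acid F6, and (COCl)2 gives the acid chloride F7.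
- Et3N removes HCl from F7 in a 1,4-sense in the presence of 9, giving 24 at or below room temperature; warming then completes the cascade of step 13 to 28.

**Step 5.** n-BuLi may metalate the ring C–H positions that lie between two oxygens instead of reacting only at the vinyl group. The terminal ynol ether may also polymerise on concentration. Fallback: a route without an alkyllithium, setting out from 5 and returning at 9.
- 5 is treated with (Z)-1,2-dichloroethene and KOH in DMSO; chloroethyne forms in the flask and the phenoxide adds to give the (Z)-2-chloroethenyl ether F8.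
- NaNH2 in liquid NH3 eliminates HCl from F8, and protonation of the sodium acetylide gives 9, which is kept in solution.

**Step 6.** The hindered phenoxide of 10, weakened by the formyl group, may couple too slowly with the electron-rich bromide, so that protodebromination of 2 takes over. Fallback: reverse the coupling type, setting out from 2 and returning at 11.
- 2 is lithiated (n-BuLi, −78 °C), borylated with B(OiPr)3 and hydrolysed to [4-(benzyloxy)-3,5-dimethoxyphenyl]boronic acid F9.
- F9 is coupled with 10 by a Chan–Lam–Evans reaction (Cu(OAc)2, pyridine, 4 Å molecular sieves, CH2Cl2, air, rt), a method that tolerates di-ortho-substituted, electron-poor phenols, to give 11.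

**Step 14.** Dealkylation at thirteen sites may stop short and leave partly alkylated congeners, and the free polyphenol may oxidise during aqueous work-up and chromatography. Fallback: isolate through a derivative, setting out from 28 and returning at 29.
- The crude product of the BBr3 reaction is acetylated (Ac2O, pyridine) to the tetradeca-O-acetate F10, which is stable to air and can be purified on silica.
- NaOMe (cat.) in degassed MeOH, followed by neutralisation with an acidic resin, releases 29.

## Further compounds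

F1 | step 13 | 2-{4-[4-(benzyloxy)-3,5-dimethoxyphenoxy]-3,5-dimethoxyphenoxy}-1,3,5-trimethoxybenzene | COc1cc(OC)c(Oc2cc(OC)c(Oc3cc(OC)c(OCc4ccccc4)c(OC)c3)c(OC)c2)c(OC)c1
F2 | step 13 | 4-[2,6-dimethoxy-4-(2,4,6-trimethoxyphenoxy)phenoxy]-2,6-dimethoxyphenol | COc1cc(OC)c(Oc2cc(OC)c(Oc3cc(OC)c(O)c(OC)c3)c(OC)c2)c(OC)c1
F3 | step 13 | 3,5-dimethoxy-4-[3,5-dimethoxy-4-(3,4,5-trimethoxyphenoxy)phenoxy]phenyl trifluoromethanesulfonate | COc1cc(OS(=O)(=O)C(F)(F)F)cc(OC)c1Oc1cc(OC)c(Oc2cc(OC)c(OC)c(OC)c2)c(OC)c1
F4 | step 13 | tetradeca-O-methyl ether of 29 (permethylated hexamer) | COc1cc(OC)c(Oc2cc(OC)c(Oc3cc(OC)c(Oc4cc(OC)c(Oc5cc(OC)c(Oc6cc(OC)c(OC)c(OC)c6)c(OC)c5)c(OC)c4)c(OC)c3)c(OC)c2)c(OC)c1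
F5 | step 12 | ethyl (2E)-4-{3,5-dimethoxy-4-[3,5-dimethoxy-4-(3,4,5-trimethoxyphenoxy)phenoxy]phenoxy}-3-ethoxybut-2-enoate | CCOC(=O)/C=C(/OCC)COc1cc(OC)c(Oc2cc(OC)c(Oc3cc(OC)c(OC)c(OC)c3)c(OC)c2)c(OC)c1
F6 | step 12 | (2E)-4-{3,5-dimethoxy-4-[3,5-dimethoxy-4-(3,4,5-trimethoxyphenoxy)phenoxy]phenoxy}-3-ethoxybut-2-enoic acid | OC(=O)/C=C(/OCC)COc1cc(OC)c(Oc2cc(OC)c(Oc3cc(OC)c(OC)c(OC)c3)c(OC)c2)c(OC)c1
F7 | step 12 | (2E)-4-{3,5-dimethoxy-4-[3,5-dimethoxy-4-(3,4,5-trimethoxyphenoxy)phenoxy]phenoxy}-3-ethoxybut-2-enoyl chloride | ClC(=O)/C=C(/OCC)COc1cc(OC)c(Oc2cc(OC)c(Oc3cc(OC)c(OC)c(OC)c3)c(OC)c2)c(OC)c1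
F8 | step 5 | 2-{[(Z)-2-chloroethenyl]oxy}-1,3-dimethoxy-5-(2,4,6-trimethoxyphenoxy)benzene | Cl/C=C\Oc1c(OC)cc(Oc2c(OC)cc(OC)cc2OC)cc1OC
F9 | step 6 | [4-(benzyloxy)-3,5-dimethoxyphenyl]boronic acid | OB(O)c1cc(OC)c(OCc2ccccc2)c(OC)c1
F10 | step 14 | tetradeca-O-acetate of 29 | CC(=O)Oc1cc(OC(C)=O)c(Oc2cc(OC(C)=O)c(Oc3cc(OC(C)=O)c(Oc4cc(OC(C)=O)c(Oc5cc(OC(C)=O)c(Oc6cc(OC(C)=O)c(OC(C)=O)c(OC(C)=O)c6)c(OC(C)=O)c5)c(OC(C)=O)c4)c(OC(C)=O)c3)c(OC(C)=O)c2)c(OC(C)=O)c1
A1 | alternative 1 | hexamer decaformate (rings A to E each with formyloxy groups at the two positions flanking the ether carbon; ring A 4-methoxy, ring F 3,4,5-trimethoxy) | COc1cc(OC=O)c(Oc2cc(OC=O)c(Oc3cc(OC=O)c(Oc4cc(OC=O)c(Oc5cc(OC=O)c(Oc6cc(OC)c(OC)c(OC)c6)c(OC=O)c5)c(OC=O)c4)c(OC=O)c3)c(OC=O)c2)c(OC=O)c1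
A2 | alternative 1 | hexamer deca-aldehyde (formyl in place of each formyloxy group of A1) | COc1cc(C=O)c(Oc2cc(C=O)c(Oc3cc(C=O)c(Oc4cc(C=O)c(Oc5cc(C=O)c(Oc6cc(OC)c(OC)c(OC)c6)c(C=O)c5)c(C=O)c4)c(C=O)c3)c(C=O)c2)c(C=O)c1
A3 | alternative 2 | hexamer with ring E as 3,5-dihydroxy-2,6-bis(methoxycarbonyl) unit, all other oxygens methylated | COc1cc(OC)c(Oc2cc(OC)c(Oc3cc(OC)c(Oc4cc(OC)c(Oc5c(C(=O)OC)c(O)c(Oc6cc(OC)c(OC)c(OC)c6)c(O)c5C(=O)OC)c(OC)c4)c(OC)c3)c(OC)c2)c(OC)c1
A4 | alternative 2 | dimethyl 3-aryloxypent-2-enedioate carrying the permethylated rings A to D on the C3 oxygen | COC(=O)CC(=CC(=O)OC)Oc1c(OC)cc(Oc2c(OC)cc(Oc3c(OC)cc(Oc4c(OC)cc(OC)cc4OC)cc3OC)cc2OC)cc1OC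
A5 | alternative 2 | dimethyl 2-(3,4,5-trimethoxyphenoxy)malonate | COC(=O)C(Oc1cc(OC)c(OC)c(OC)c1)C(=O)OC
A6 | alternative 3 | hexamer with ring F as 3,5-dihydroxy-4-methoxyphenyl ether, all other oxygens methylated | COc1cc(OC)c(Oc2cc(OC)c(Oc3cc(OC)c(Oc4cc(OC)c(Oc5cc(OC)c(Oc6cc(O)c(OC)c(O)c6)c(OC)c5)c(OC)c4)c(OC)c3)c(OC)c2)c(OC)c1
A7 | alternative 3 | 4-aryloxy-6-(methoxymethyl)-2H-pyran-2-one carrying the permethylated rings A to E on the C4 oxygen | COCC1=CC(Oc2c(OC)cc(Oc3c(OC)cc(Oc4c(OC)cc(Oc5c(OC)cc(Oc6c(OC)cc(OC)cc6OC)cc5OC)cc4OC)cc3OC)cc2OC)=CC(=O)O1
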